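## Analysis of the target

The target is a 12-membered macrodiolide built head to tail from two different 6-(1,2-dihydroxypropyl)benzoic acids. Ring carbons are cited below with the ring letter in brackets, C1(A) to C6(A) and C1(B) to C6(B). In each ring C1 carries the ester carbonyl and C6 the chain C1'H(OH)–C2'H(CH3)–O, whose C2' oxygen is acylated by the carbonyl of the other ring. Ring A has OH, OMe, OH on C2(A), C3(A), C4(A) and its only aryl hydrogen on C5(A); ring B is hexasubstituted, with OH, OMe, OH, OH on C2(B) to C5(B). There are four stereocentres: (1'R,2'S) in the A half and (1'R,2'R) in the B half. The two benzylic centres therefore have the same sense and the two methyl carbinol centres the opposite one, and the halves otherwise differ only by the oxygen on C5.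

Each free C1' hydroxyl sits ortho to an ester carbonyl and can contract the macrocycle to a phthalide. Any open-chain intermediate with a free C2' hydroxyl next to its own ester can close to a dihydroisocoumarin. Ring B is an air-sensitive hydroxyhydroquinone whose C5(B) phenol is ortho to the benzylic C1' oxygen. The hard parts are the two esters of 2,6-disubstituted benzoic acids with hindered secondary alcohols and the hexasubstituted ring B.

The strategy rests on the fact that C4(A), C5(A), C6(A), C1', C2' and the methyl group of the A half are carbons C1–C6 of L-rhamnose. The sugar C4 and C5 oxygens are already (1'R,2'S), and the pyranose oxygen is the C2' oxygen. A sugar-derived 5,6-dihydropyran-2-one then needs only the bonds C1(A)–C6(A) and C3(A)–C4(A) to a four-carbon keto ester to become ring A. Ring B is the same unit after oxidation at C5 and inversion at C2'.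

## Retrosynthetic reasoning

The last operation removes all protecting groups at once: 22 is traced back to its heptabenzyl ether 21, in which the five phenols and both C1' hydroxyls carry the same group. Free C1' hydroxyls next to ester carbonyls and the free ring B triol then exist only after a final neutral step. The forward reaction must cleave seven protecting-group C–O bonds and leave the two benzylic C1'–O bonds of the skeleton intact.

21 is opened at the ester between the ring B carbonyl and the C2' oxygen of the A half, which gives hydroxy acid 20. The cut is made at the acyl carbon because this C2' centre is the one taken unchanged from the sugar, so the forward ring closure must proceed with retention. Making this hindered acyl transfer the intramolecular one gives it the better chance.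

20 is led back through 19 and 18 to acid 13 and alcohol 17. Here the second ester is cut between the ester oxygen and C2' of the B half, not at the acyl carbon. The forward reaction is a Mitsunobu displacement by the carboxylate of 13. It avoids acyl activation of a di-ortho-substituted benzoic acid in the intermolecular step, and its inversion turns the (2'S) centre of 17 into the (2'R) centre the B half needs.

13 and 17 are both derived from one resorcylate, 11. 13 needs only benzylation (12) and loss of the allyl ester. 17 needs oxidation of the single aryl C–H to the hydroxyquinone 14, reduction to 15, benzylation to 16 and removal of the silyl ether. One ring-forming sequence thus supplies both aromatic halves and three of the four stereocentres.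

11 comes from the cyclohexane-1,3-dione 10 by dehydrogenation. This removes the ring CH stereocentre and sets OH, OMe, OH on C2(A), C3(A), C4(A) without any aromatic substitution chemistry.

10, through 9 and 8, is disconnected at C1(A)–C6(A) and C3(A)–C4(A) into lactone 5 and keto ester 7. These two bonds are chosen because 5 is a 1,3-bis-electrophile (its ring C4 and the lactone carbonyl) and 7 a 1,3-bis-nucleophile (its C2 and the methoxy-bearing C4). The acylation releases the ring oxygen of 5 as the C2' hydroxyl, so no stereocentre has to be created. The forward step must add conjugately before the lactone is opened by base, and the C1' protecting group must not move to the liberated oxygen.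

5 is reached from the commercial glycal diacetate 1 through 2, 3 and 4 by allylic rearrangement, exchange of acetate for benzyl and oxidation of the acetal carbon. 7 is the transesterification product of 6.

## Alternatives that were turned down

Alternative 1: The cut is the aryl–C1' bond of the A half, C6(A)–C1', with both ester bonds already in place. In the forward direction the open-chain aryl iodide A1, whose ring B carboxyl is esterified with an α-hydroxy aldehyde unit, is treated under Nozaki–Hiyama–Kishi conditions (CrCl2 with catalytic NiCl2). The aryl group adds to the tethered aldehyde and gives the macrocycle A2 and the C1' carbinol in one step.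
- For it: the ring is closed by C–C bond formation and not by acylation of a hindered alcohol. On this point it is stronger than the chosen route, whose ring closure (step 16) is a difficult acyl transfer.
- Against it: the new alkoxide appears ortho to the ring A ester carbonyl, the very arrangement that collapses to a phthalide and would open the macrocycle. The α-acyloxy aldehyde can epimerise and undergo acyl shift, and the C1' configuration would depend on 1,2-induction inside a forming medium ring. Ring B with its (1'R,2'R) chain would still need a separate aromatic synthesis.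
- Comparison: the chosen route takes C1' from the sugar, so no selectivity question arises there, and keeps that oxygen protected to the end; the price is the hard macrolactonisation.

Alternative 2: The cut is ring B itself, at C1(B)–C2(B), back to a four-membered ring. The cyclobutenone A4 would be made by adding an alkenyl anion to a squarate. This anion carries a tert-butyl ester and an acetonide-protected diol whose two stereocentres are taken from L-threonine A3. Heating A4 opens it to a dienylketene, 6π-closure forms C1(B)–C2(B), and tautomerisation gives the hydroquinone A5.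
- For it: the hexasubstituted ring arises with every oxygen placed and differentiated, and the (1'R,2'R) chain comes with the right configuration from the amino acid A3. On both points it is stronger than the chosen route, where the C5(B) oxygen comes from a late arene oxidation (step 10) and the B-chain C2' centre from an inversion (step 13).
- Against it: only ring B is solved, so ring A and the macrocycle need a second, unrelated sequence. The alkenyl anion bears an ester on its β-carbon and must add regioselectively to an unsymmetrical squarate. A5 is an air-sensitive hydroquinone with two phenols to tell apart, and acid is needed to remove acetonide and tert-butyl ester in a molecule that lactonises easily.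
- Comparison: the chosen route makes both aromatic halves from one annulation product (11), one ring-forming sequence in place of two, and accepts two steps of lower certainty.

Alternative 3: The cuts are C6(A)–C5(A) and C1(A)–C2(A) of ring A, made after the ester between the ring A carbonyl and the B-chain C2' oxygen exists. The ynoate A6, already esterified with the ring B half, would react with the oxygenated diene A7 in a [4+2] cycloaddition; loss of an alkoxy group as its alcohol aromatises the adduct to A8.
- For it: that ester is formed from an unhindered alkynoic acid, so neither a hindered acyl transfer nor an SN2 reaction at the carbinol is needed for it. This is stronger than step 13 of the chosen route, and the regiochemistry of such polarised dienes follows their electronics.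
- Against it: the β-branched, γ,δ-dioxygenated ynoate is a slow dienophile and the ketene-acetal diene is thermally and hydrolytically labile. The A-chain stereocentres must be set by separate asymmetric steps. In A8 the A-chain C2' centre has the configuration opposite to the target's, so the final closure would have to be an invertive lactonisation at a hindered carbinol, and ring B needs its own synthesis.
- Comparison: the chosen route obtains ring A, its substitution pattern and its two stereocentres in one step from the sugar lactone and re-uses them for ring B.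

Key step: step 6

## Remarks on the chemistry (assumptions)

- 3,4-Di-O-acetyl-L-rhamnal (1), the commercial glycal of L-rhamnose, is taken as the entry point; it is what the standard acetylation–bromination–zinc reduction of the sugar delivers.
- The C1' oxygen is carried as a benzyl ether and not as a silyl ether: a silyl group would migrate to the neighbouring C2' oxygen once that oxygen is released in step 6, and benzyl cannot.
- Diones 9 and 10 are drawn as dienols; they are tautomeric mixtures, and their ring CH centre is lost in step 7.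

## Route

Step 1
Reactants: 1 3,4-di-O-acetyl-L-rhamnal
Product: 2 ethyl 4-O-acetyl-2,3,6-trideoxy-α-L-erythro-hex-2-enopyranoside
Conditions: EtOH (3 equiv), BF3·OEt2 (cat.), CH2Cl2, 0 °C → rt
Reagents that add atoms: ethanol, CCO
Why: Ferrier rearrangement: the Lewis acid ionises the allylic C3 acetate and ethanol adds to C1 of the allyloxocarbenium ion, mainly trans to the C5 methyl group. The anomeric centre is destroyed in step 4, so its configuration does not matter; sugar C4 and C5 are untouched.

Step 2
Reactants: 2 ethyl 4-O-acetyl-2,3,6-trideoxy-α-L-erythro-hex-2-enopyranoside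
Product: 3 ethyl 2,3,6-trideoxy-α-L-erythro-hex-2-enopyranoside
Conditions: K2CO3 (cat.), MeOH, rt
Reagents that add atoms: none
Why: Base-catalysed methanolysis of the acetate; the acetal and the allylic stereocentre are stable to these conditions.

Step 3
Reactants: 3 ethyl 2,3,6-trideoxy-α-L-erythro-hex-2-enopyranoside
Product: 4 ethyl 4-O-benzyl-2,3,6-trideoxy-α-L-erythro-hex-2-enopyranoside
Conditions: NaH, BnBr, Bu4NI (cat.), DMF, 0 °C → rt
Reagents that add atoms: benzyl bromide, BrCc1ccccc1
Why: Williamson etherification at the acetal stage, where strong base is harmless. The benzyl ether cannot migrate to a neighbouring alkoxide and falls in the final hydrogenolysis.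

Step 4
Reactants: 4 ethyl 4-O-benzyl-2,3,6-trideoxy-α-L-erythro-hex-2-enopyranoside
Product: 5 (5R,6S)-5-(benzyloxy)-6-methyl-5,6-dihydro-2H-pyran-2-one
Conditions: mCPBA, BF3·OEt2, CH2Cl2, −20 → 0 °C
Reagents that add atoms: 3-chloroperbenzoic acid, OOC(=O)c1cccc(Cl)c1
Why: Lewis-acid-mediated peracid oxidation of a cyclic acetal to a lactone: the oxocarbenium ion is captured at C1 by the peracid and the anomeric perester fragments to the lactone and 3-chlorobenzoic acid. The electron-poor ring alkene and the benzyl ether are not attacked at this temperature.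

Step 5
Reactants: 6 methyl 4-methoxy-3-oxobutanoate
Product: 7 allyl 4-methoxy-3-oxobutanoate
Conditions: allyl alcohol (5 equiv), DMAP (cat.), toluene, reflux, MeOH distilled off
Reagents that add atoms: allyl alcohol, C=CCO
Why: DMAP-catalysed transesterification of a β-keto ester, driven by removal of methanol. The allyl ester can later be removed with zerovalent palladium in the presence of benzyl ethers and the silyl ether.

Step 6
Reactants: 5 (5R,6S)-5-(benzyloxy)-6-methyl-5,6-dihydro-2H-pyran-2-one; 7 allyl 4-methoxy-3-oxobutanoate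
Product: 10 allyl (6R)-6-[(1R,2S)-1-(benzyloxy)-2-(triethylsilyloxy)propyl]-2,4-dihydroxy-3-methoxycyclohexa-1,3-diene-1-carboxylate, via Michael adduct 8 (not isolated), via hydroxy dione 9 (not isolated)
Conditions: 7 (1.1 equiv), NaH (1.05 equiv), THF, 0 °C; add 5, 0 °C → rt; KOtBu (1.2 equiv), 0 °C → rt; AcOH; imidazole, TESCl, DMF, 0 °C → rt; cold aq. citric acid work-up
Reagents that add atoms: chlorotriethylsilane, CC[Si](CC)(CC)Cl
Why: Proposed new method: the sodium enolate of 7, a soft stabilised anion, adds through its central carbon to the β-carbon (ring C4) of lactone 5, forming the C1(A)–C6(A) bond, and proton transfer gives the keto ester enolate of 8; KOtBu then reversibly forms the enolate at the methoxy-bearing carbon, which attacks the lactone carbonyl to form the C3(A)–C4(A) bond, and collapse of the tetrahedral intermediate expels the C2' oxygen while the new 1,3-dione is deprotonated at once, which makes the sequence irreversible and gives 9. The closest known reaction type is the Michael–Claisen (Michael–Dieckmann) annulation of β-keto esters with acyclic α,β-unsaturated esters to 4-alkoxycarbonylcyclohexane-1,3-diones, together with the acylation of keto ester dianions by lactones; what is new is that one unsaturated δ-lactone serves as Michael acceptor and as acyl donor, so that the Claisen step turns the heterocycle into the carbocycle. Ring A closes in the 6-exo-trig mode, the only ring size open to the system, since the other possible acylations would give four-membered rings. The ring CH centre C6(A) should form anti to the neighbouring benzyloxy group by axial attack on the half-chair, but it is removed in step 7; C1' and C2' are carried over from 5 and lie α to no carbonyl group after the addition. The step needs conjugate addition to win over vinylogous deprotonation at ring C5 of 5, which would open the lactone to a dienoate; this is secured by using the weakly basic monoanion of 7 with no excess of NaH and by adding KOtBu only when the enoate has been consumed. The benzyl ether at C1' cannot migrate to the liberated C2' oxygen, the C1(A) ester is deactivated as part of the enolate while the medium is basic, and the C2' hydroxyl is silylated in the same flask after neutralisation so that it cannot lactonise later. Any enol silyl ether formed on the dione oxygens is hydrolysed again in the citric acid work-up, which the secondary triethylsilyl ether should survive.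

Step 7
Reactants: 10 allyl (6R)-6-[(1R,2S)-1-(benzyloxy)-2-(triethylsilyloxy)propyl]-2,4-dihydroxy-3-methoxycyclohexa-1,3-diene-1-carboxylate
Product: 11 allyl 6-[(1R,2S)-1-(benzyloxy)-2-(triethylsilyloxy)propyl]-2,4-dihydroxy-3-methoxybenzoate
Conditions: DDQ (1.2 equiv), 1,4-dioxane (dry), rt → 50 °C
Reagents that add atoms: none
Why: Quinone dehydrogenation of a 2,4-dioxocyclohexanecarboxylate to the resorcylate (hydride abstraction from the ring CH2, proton loss from the ring CH), driven by aromatisation. Without water the benzyl and silyl ethers are not cleaved, and position 3 is blocked by the methoxy group, so no over-oxidation is expected there.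

Step 8
Reactants: 11 allyl 6-[(1R,2S)-1-(benzyloxy)-2-(triethylsilyloxy)propyl]-2,4-dihydroxy-3-methoxybenzoate
Product: 12 allyl 2,4-bis(benzyloxy)-6-[(1R,2S)-1-(benzyloxy)-2-(triethylsilyloxy)propyl]-3-methoxybenzoate
Conditions: BnBr (2.5 equiv), K2CO3, Bu4NI (cat.), DMF, 50 °C
Reagents that add atoms: benzyl bromide, BrCc1ccccc1
Why: Phenol O-alkylation; warm DMF is used because the hydroxyl on C2(A) is hydrogen-bonded to the ester. The silyl ether on C2' keeps this oxygen from attacking the allyl ester under base.

Step 9
Reactants: 12 allyl 2,4-bis(benzyloxy)-6-[(1R,2S)-1-(benzyloxy)-2-(triethylsilyloxy)propyl]-3-methoxybenzoate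
Product: 13 2,4-bis(benzyloxy)-6-[(1R,2S)-1-(benzyloxy)-2-(triethylsilyloxy)propyl]-3-methoxybenzoic acid
Conditions: Pd(PPh3)4 (5 mol%), morpholine, THF, rt; aq. NaH2PO4 work-up
Reagents that add atoms: none
Why: Tsuji–Trost deallylation: zerovalent palladium ionises the allyl ester to a π-allyl complex that morpholine captures. The hindered ester is cleaved at the alkyl–oxygen bond, so its steric shielding does not matter.

Step 10
Reactants: 11 allyl 6-[(1R,2S)-1-(benzyloxy)-2-(triethylsilyloxy)propyl]-2,4-dihydroxy-3-methoxybenzoate
Product: 14 allyl 2-[(1R,2S)-1-(benzyloxy)-2-(triethylsilyloxy)propyl]-4-hydroxy-5-methoxy-3,6-dioxocyclohexa-1,4-diene-1-carboxylate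
Conditions: Fremy's salt (KSO3)2NO (2.5 equiv), KH2PO4 buffer (pH 6), acetone/H2O, rt
Reagents that add atoms: potassium nitrosodisulfonate, [K+].[K+].[O]N(S(=O)(=O)[O-])S(=O)(=O)[O-]
Why: Teuber oxidation: one nitroxyl radical forms the phenoxyl radical and a second adds at the only free ring position, which is para to the C2 oxygen and ortho to the C4 oxygen; loss of imidodisulfonate gives the hydroxy-p-quinone. The near-neutral medium spares the silyl ether, the allyl ester and the benzyl ether.

Step 11
Reactants: 14 allyl 2-[(1R,2S)-1-(benzyloxy)-2-(triethylsilyloxy)propyl]-4-hydroxy-5-methoxy-3,6-dioxocyclohexa-1,4-diene-1-carboxylate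
Product: 16 allyl 2,4,5-tris(benzyloxy)-6-[(1R,2S)-1-(benzyloxy)-2-(triethylsilyloxy)propyl]-3-methoxybenzoate, via hydroquinone 15 (not isolated)
Conditions: Na2S2O4, EtOAc/H2O, rt, Ar; organic phase dried and concentrated under Ar; BnBr (4 equiv), K2CO3, Bu4NI (cat.), DMF, 50 °C, Ar
Reagents that add atoms: benzyl bromide, BrCc1ccccc1
Why: Dithionite reduces the quinone to the 2,4,5-triol, which is alkylated at once under argon because it reoxidises in air. Fast O-benzylation of the phenoxide on C5(B) also removes the risk of quinone methide formation at C1'.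

Step 12
Reactants: 16 allyl 2,4,5-tris(benzyloxy)-6-[(1R,2S)-1-(benzyloxy)-2-(triethylsilyloxy)propyl]-3-methoxybenzoate
Product: 17 allyl 2,4,5-tris(benzyloxy)-6-[(1R,2S)-1-(benzyloxy)-2-hydroxypropyl]-3-methoxybenzoate
Conditions: HF·pyridine, pyridine, THF, 0 °C
Reagents that add atoms: none
Why: Fluoride-assisted cleavage of the triethylsilyl ether under buffered, weakly acidic conditions. No alkoxide is formed, so the free hydroxyl does not close onto the hindered allyl ester; 17 is used directly.

Step 13
Reactants: 13 2,4-bis(benzyloxy)-6-[(1R,2S)-1-(benzyloxy)-2-(triethylsilyloxy)propyl]-3-methoxybenzoic acid; 17 allyl 2,4,5-tris(benzyloxy)-6-[(1R,2S)-1-(benzyloxy)-2-hydroxypropyl]-3-methoxybenzoate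
Product: 18 allyl 2,4,5-tris(benzyloxy)-6-[(1R,2R)-1-(benzyloxy)-2-({2,4-bis(benzyloxy)-6-[(1R,2S)-1-(benzyloxy)-2-(triethylsilyloxy)propyl]-3-methoxybenzoyl}oxy)propyl]-3-methoxybenzoate
Conditions: PPh3, DIAD, toluene, 0 °C → rt
Reagents that add atoms: none
Why: Mitsunobu esterification: the C2' hydroxyl of 17 is activated as its oxyphosphonium ion and displaced by the carboxylate of 13 in an SN2 reaction. The inversion turns (2'S) into the (2'R) centre of the B half. The di-ortho-substituted acid reacts as a nucleophile, so its hindered carbonyl carbon is not involved.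

Step 14
Reactants: 18 allyl 2,4,5-tris(benzyloxy)-6-[(1R,2R)-1-(benzyloxy)-2-({2,4-bis(benzyloxy)-6-[(1R,2S)-1-(benzyloxy)-2-(triethylsilyloxy)propyl]-3-methoxybenzoyl}oxy)propyl]-3-methoxybenzoate
Product: 19 2,4,5-tris(benzyloxy)-6-[(1R,2R)-1-(benzyloxy)-2-({2,4-bis(benzyloxy)-6-[(1R,2S)-1-(benzyloxy)-2-(triethylsilyloxy)propyl]-3-methoxybenzoyl}oxy)propyl]-3-methoxybenzoic acid
Conditions: Pd(PPh3)4 (5 mol%), morpholine, THF, rt; aq. NaH2PO4 work-up
Reagents that add atoms: none
Why: Tsuji–Trost deallylation as in step 9. It is run before the desilylation so that the A-chain hydroxyl is still masked while an amine is present.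

Step 15
Reactants: 19 2,4,5-tris(benzyloxy)-6-[(1R,2R)-1-(benzyloxy)-2-({2,4-bis(benzyloxy)-6-[(1R,2S)-1-(benzyloxy)-2-(triethylsilyloxy)propyl]-3-methoxybenzoyl}oxy)propyl]-3-methoxybenzoic acid
Product: 20 2,4,5-tris(benzyloxy)-6-[(1R,2R)-1-(benzyloxy)-2-({2,4-bis(benzyloxy)-6-[(1R,2S)-1-(benzyloxy)-2-hydroxypropyl]-3-methoxybenzoyl}oxy)propyl]-3-methoxybenzoic acid
Conditions: HF·pyridine, pyridine, THF, 0 °C → rt
Reagents that add atoms: none
Why: Desilylation as in step 12; the hindered benzoate ester and the benzyl ethers are inert to buffered HF. The hydroxy acid is taken on without storage.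

Step 16
Reactants: 20 2,4,5-tris(benzyloxy)-6-[(1R,2R)-1-(benzyloxy)-2-({2,4-bis(benzyloxy)-6-[(1R,2S)-1-(benzyloxy)-2-hydroxypropyl]-3-methoxybenzoyl}oxy)propyl]-3-methoxybenzoic acid
Product: 21 hepta-O-benzyl ether of the target (12-membered dilactone in which the five phenols and both C1' hydroxyls are benzylated; A half (1'R,2'S), B half (1'R,2'R))
Conditions: 2-chloro-1-methylpyridinium iodide, Et3N, CH2Cl2/MeCN, reflux, syringe-pump addition of 20 (final 1 mM)
Reagents that add atoms: none
Why: Mukaiyama macrolactonisation: the carboxylate is activated as a transient 2-acyloxy-1-methylpyridinium ion and attacked by the A-chain C2' hydroxyl with retention. This activation is a known way to lactonise 2,6-disubstituted benzoic hydroxy acids. High dilution favours the 12-membered ring over oligomers.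

Step 17
Reactants: 21 hepta-O-benzyl ether of the target
Product: 22 CNP0086623.4 (target)
Conditions: H2 (1 atm), Pd/C (10%), EtOAc/MeOH, rt, neutral; filtration and concentration under Ar
Reagents that add atoms: none
Why: Hydrogenolysis of five aryl benzyl ethers and two alkyl benzyl ethers at the unsubstituted benzylic carbon. The skeletal C1'–O bonds are secondary and flanked by fully substituted, di-ortho-substituted arenes that adsorb poorly on the catalyst, and no acid or base is present to trigger phthalide formation.

## Compound list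

1 | 3,4-di-O-acetyl-L-rhamnal (3,4-di-O-acetyl-1,5-anhydro-2,6-dideoxy-L-arabino-hex-1-enitol) | C[C@H]1[C@H](OC(C)=O)[C@@H](OC(C)=O)C=CO1 | starting material
2 | ethyl 4-O-acetyl-2,3,6-trideoxy-α-L-erythro-hex-2-enopyranoside | CCO[C@H]1C=C[C@@H](OC(C)=O)[C@H](C)O1 | intermediate
3 | ethyl 2,3,6-trideoxy-α-L-erythro-hex-2-enopyranoside | CCO[C@H]1C=C[C@@H](O)[C@H](C)O1 | intermediate
4 | ethyl 4-O-benzyl-2,3,6-trideoxy-α-L-erythro-hex-2-enopyranoside | CCO[C@H]1C=C[C@@H](OCc2ccccc2)[C@H](C)O1 | intermediate
5 | (5R,6S)-5-(benzyloxy)-6-methyl-5,6-dihydro-2H-pyran-2-one | O=C1O[C@@H](C)[C@H](OCc2ccccc2)C=C1 | intermediate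
6 | methyl 4-methoxy-3-oxobutanoate | COCC(=O)CC(=O)OC | starting material
7 | allyl 4-methoxy-3-oxobutanoate | C=CCOC(=O)CC(=O)COC | intermediate
8 | allyl 2-[(2S,3R,4R)-3-(benzyloxy)-2-methyl-6-oxooxan-4-yl]-4-methoxy-3-oxobutanoate (epimers at C2 of the butanoate) | O=C1C[C@H](C(C(=O)COC)C(=O)OCC=C)[C@@H](OCc2ccccc2)[C@H](C)O1 | intermediate
9 | allyl (6R)-6-[(1R,2S)-1-(benzyloxy)-2-hydroxypropyl]-2,4-dihydroxy-3-methoxycyclohexa-1,3-diene-1-carboxylate (dienol form of the 3-methoxy-2,4-dioxocyclohexanecarboxylate) | O[C@@H](C)[C@H](OCc1ccccc1)[C@@H]1CC(O)=C(OC)C(O)=C1C(=O)OCC=C | intermediate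
10 | allyl (6R)-6-[(1R,2S)-1-(benzyloxy)-2-(triethylsilyloxy)propyl]-2,4-dihydroxy-3-methoxycyclohexa-1,3-diene-1-carboxylate | CC[Si](CC)(CC)O[C@@H](C)[C@H](OCc1ccccc1)[C@@H]1CC(O)=C(OC)C(O)=C1C(=O)OCC=C | intermediate
11 | allyl 6-[(1R,2S)-1-(benzyloxy)-2-(triethylsilyloxy)propyl]-2,4-dihydroxy-3-methoxybenzoate | CC[Si](CC)(CC)O[C@@H](C)[C@H](OCc1ccccc1)c1cc(O)c(OC)c(O)c1C(=O)OCC=C | intermediate
12 | allyl 2,4-bis(benzyloxy)-6-[(1R,2S)-1-(benzyloxy)-2-(triethylsilyloxy)propyl]-3-methoxybenzoate | CC[Si](CC)(CC)O[C@@H](C)[C@H](OCc1ccccc1)c1cc(OCc2ccccc2)c(OC)c(OCc2ccccc2)c1C(=O)OCC=C | intermediate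
13 | 2,4-bis(benzyloxy)-6-[(1R,2S)-1-(benzyloxy)-2-(triethylsilyloxy)propyl]-3-methoxybenzoic acid | CC[Si](CC)(CC)O[C@@H](C)[C@H](OCc1ccccc1)c1cc(OCc2ccccc2)c(OC)c(OCc2ccccc2)c1C(=O)O | intermediate
14 | allyl 2-[(1R,2S)-1-(benzyloxy)-2-(triethylsilyloxy)propyl]-4-hydroxy-5-methoxy-3,6-dioxocyclohexa-1,4-diene-1-carboxylate | CC[Si](CC)(CC)O[C@@H](C)[C@H](OCc1ccccc1)C1=C(C(=O)OCC=C)C(=O)C(OC)=C(O)C1=O | intermediate
15 | allyl 6-[(1R,2S)-1-(benzyloxy)-2-(triethylsilyloxy)propyl]-2,4,5-trihydroxy-3-methoxybenzoate | CC[Si](CC)(CC)O[C@@H](C)[C@H](OCc1ccccc1)c1c(O)c(O)c(OC)c(O)c1C(=O)OCC=C | intermediate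
16 | allyl 2,4,5-tris(benzyloxy)-6-[(1R,2S)-1-(benzyloxy)-2-(triethylsilyloxy)propyl]-3-methoxybenzoate | CC[Si](CC)(CC)O[C@@H](C)[C@H](OCc1ccccc1)c1c(OCc2ccccc2)c(OCc2ccccc2)c(OC)c(OCc2ccccc2)c1C(=O)OCC=C | intermediate
17 | allyl 2,4,5-tris(benzyloxy)-6-[(1R,2S)-1-(benzyloxy)-2-hydroxypropyl]-3-methoxybenzoate | O[C@@H](C)[C@H](OCc1ccccc1)c1c(OCc2ccccc2)c(OCc2ccccc2)c(OC)c(OCc2ccccc2)c1C(=O)OCC=C | intermediate
18 | allyl 2,4,5-tris(benzyloxy)-6-[(1R,2R)-1-(benzyloxy)-2-({2,4-bis(benzyloxy)-6-[(1R,2S)-1-(benzyloxy)-2-(triethylsilyloxy)propyl]-3-methoxybenzoyl}oxy)propyl]-3-methoxybenzoate | CC[Si](CC)(CC)O[C@@H](C)[C@H](OCc1ccccc1)c1cc(OCc2ccccc2)c(OC)c(OCc2ccccc2)c1C(=O)O[C@H](C)[C@H](OCc1ccccc1)c1c(OCc2ccccc2)c(OCc2ccccc2)c(OC)c(OCc2ccccc2)c1C(=O)OCC=C | intermediate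
19 | 2,4,5-tris(benzyloxy)-6-[(1R,2R)-1-(benzyloxy)-2-({2,4-bis(benzyloxy)-6-[(1R,2S)-1-(benzyloxy)-2-(triethylsilyloxy)propyl]-3-methoxybenzoyl}oxy)propyl]-3-methoxybenzoic acid | CC[Si](CC)(CC)O[C@@H](C)[C@H](OCc1ccccc1)c1cc(OCc2ccccc2)c(OC)c(OCc2ccccc2)c1C(=O)O[C@H](C)[C@H](OCc1ccccc1)c1c(OCc2ccccc2)c(OCc2ccccc2)c(OC)c(OCc2ccccc2)c1C(=O)O | intermediate
20 | 2,4,5-tris(benzyloxy)-6-[(1R,2R)-1-(benzyloxy)-2-({2,4-bis(benzyloxy)-6-[(1R,2S)-1-(benzyloxy)-2-hydroxypropyl]-3-methoxybenzoyl}oxy)propyl]-3-methoxybenzoic acid | O[C@@H](C)[C@H](OCc1ccccc1)c1cc(OCc2ccccc2)c(OC)c(OCc2ccccc2)c1C(=O)O[C@H](C)[C@H](OCc1ccccc1)c1c(OCc2ccccc2)c(OCc2ccccc2)c(OC)c(OCc2ccccc2)c1C(=O)O | intermediate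
21 | hepta-O-benzyl ether of the target (benzyl ethers on the C2 and C4 oxygens of ring A, on the C2, C4 and C5 oxygens of ring B and on both C1' oxygens) | COc1c(OCc3ccccc3)cc2c(c1OCc1ccccc1)C(=O)O[C@H](C)[C@H](OCc1ccccc1)c1c(OCc3ccccc3)c(OCc3ccccc3)c(OC)c(OCc3ccccc3)c1C(=O)O[C@@H](C)[C@@H]2OCc1ccccc1 | intermediate
22 | CNP0086623.4 | COc1c(O)cc2c(c1O)C(=O)O[C@H](C)[C@H](O)c1c(O)c(O)c(OC)c(O)c1C(=O)O[C@@H](C)[C@@H]2O | target

## Step count and steps least certain to work

Total: 17 steps. Longest linear sequence: 14 steps (steps 1–4, 6, 7, 10–17); the A branch (steps 8, 9) and step 5 run in parallel.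

Step 6 (key step, the one step that bears the label "Proposed new method:"). Three processes may intervene. Vinylogous deprotonation at ring C5 of the lactone can open the ring to a dienoate before conjugate addition. The sequence can stop after the Michael addition if the second enolate does not acylate. The benzyloxy group can be eliminated, or the freed hydroxyl can lactonise, under prolonged base. The fallback uses known reactions only and sets out from 5 and 7. The conjugate addition is run alone with catalytic DBU and the adduct 8 is isolated. Its lactone is opened with Me3Al/MeNH(OMe)·HCl to the hydroxy Weinreb amide F1, and the hydroxyl is silylated (TESCl, imidazole) to the silyl ether F2. The keto ester dianion of F2 (NaH, then LDA, THF, −78 → 0 °C) is then acylated intramolecularly by the amide, which returns to the route at 10.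

Step 10. The resorcinol is deactivated by the ester and one phenol is hydrogen-bonded, so oxidation may be slow. Prolonged exposure invites oxidative coupling or degradation of the hydroxyquinone. The fallback sets out from 11. Ortho-formylation next to the C4 phenol at the only free ring position (MgCl2, Et3N, paraformaldehyde, MeCN, reflux) gives the salicylaldehyde F3. Dakin oxidation (H2O2, NaHCO3, THF/H2O) with hydrolysis of the aryl formate gives hydroquinone 15, which re-enters the route at the benzylation of step 11 and reaches 16.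

Step 13. The activated carbinol is flanked by a branched, oxygenated benzylic carbon. Displacement by the bulky carboxylate may therefore lose to elimination towards an enol ether, or to participation of the neighbouring allyl ester carbonyl. The fallback sets out from 17. Mitsunobu inversion with the small, acidic chloroacetic acid gives the (1R,2R)-chloroacetate F4, and thiourea removes the chloroacetyl group to give the (1R,2R)-alcohol F5. F5 is acylated with 13 (2-chloro-1-methylpyridinium iodide, Et3N, DMAP) with retention, which returns to 18.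

Step 16. Acyl transfer at the di-ortho-substituted acyl group may be slow. This leaves time for oligomerisation, for attack of the C1' ether oxygen on the activated acyl group (phthalide formation with loss of the benzyl group), or for shift of the existing ester to the free hydroxyl (dihydroisocoumarin formation). The fallback exchanges the roles of the two ester bonds. From 16, deallylation as in step 9 gives the acid F6; from 12, desilylation as in step 12 gives the alcohol F7. Acylation of F7 with F6 (2-chloro-1-methylpyridinium iodide, Et3N, DMAP) gives the diester F8, deallylation gives the acid F9, and desilylation gives the hydroxy acid F10, whose B-chain C2' hydroxyl still has the (S) configuration. Mitsunobu macrolactonisation (PPh3, DIAD, toluene, high dilution) closes the ring with inversion at that centre and returns to 21.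

Step 17. Hydrogenolysis may go on to cleave the skeletal benzylic C1'–O bonds, above all in ring B once the ortho phenol is free. The ring B triol may also oxidise in air during isolation. The fallback sets out from 21 and removes the benzyl groups without hydrogen, by BCl3 and pentamethylbenzene in CH2Cl2 at −78 °C, giving 22 directly; no new compound is involved (F0).

## Further compounds

F1 | step 6 | allyl (3R,4R,5S)-4-(benzyloxy)-5-hydroxy-2-(2-methoxyacetyl)-3-{2-[methoxy(methyl)amino]-2-oxoethyl}hexanoate (epimers at C2) | C=CCOC(=O)C(C(=O)COC)[C@@H](CC(=O)N(C)OC)[C@@H](OCc1ccccc1)[C@H](C)O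
F2 | step 6 | allyl (3R,4R,5S)-4-(benzyloxy)-2-(2-methoxyacetyl)-3-{2-[methoxy(methyl)amino]-2-oxoethyl}-5-(triethylsilyloxy)hexanoate (epimers at C2) | C=CCOC(=O)C(C(=O)COC)[C@@H](CC(=O)N(C)OC)[C@@H](OCc1ccccc1)[C@H](C)O[Si](CC)(CC)CC
F3 | step 10 | allyl 6-[(1R,2S)-1-(benzyloxy)-2-(triethylsilyloxy)propyl]-5-formyl-2,4-dihydroxy-3-methoxybenzoate | CC[Si](CC)(CC)O[C@@H](C)[C@H](OCc1ccccc1)c1c(C=O)c(O)c(OC)c(O)c1C(=O)OCC=C
F4 | step 13 | allyl 2,4,5-tris(benzyloxy)-6-[(1R,2R)-1-(benzyloxy)-2-(2-chloroacetoxy)propyl]-3-methoxybenzoate | ClCC(=O)O[C@H](C)[C@H](OCc1ccccc1)c1c(OCc2ccccc2)c(OCc2ccccc2)c(OC)c(OCc2ccccc2)c1C(=O)OCC=C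
F5 | step 13 | allyl 2,4,5-tris(benzyloxy)-6-[(1R,2R)-1-(benzyloxy)-2-hydroxypropyl]-3-methoxybenzoate | O[C@H](C)[C@H](OCc1ccccc1)c1c(OCc2ccccc2)c(OCc2ccccc2)c(OC)c(OCc2ccccc2)c1C(=O)OCC=C
F6 | step 16 | 2,4,5-tris(benzyloxy)-6-[(1R,2S)-1-(benzyloxy)-2-(triethylsilyloxy)propyl]-3-methoxybenzoic acid | CC[Si](CC)(CC)O[C@@H](C)[C@H](OCc1ccccc1)c1c(OCc2ccccc2)c(OCc2ccccc2)c(OC)c(OCc2ccccc2)c1C(=O)O
F7 | step 16 | allyl 2,4-bis(benzyloxy)-6-[(1R,2S)-1-(benzyloxy)-2-hydroxypropyl]-3-methoxybenzoate | O[C@@H](C)[C@H](OCc1ccccc1)c1cc(OCc2ccccc2)c(OC)c(OCc2ccccc2)c1C(=O)OCC=C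
F8 | step 16 | allyl 2,4-bis(benzyloxy)-6-[(1R,2S)-1-(benzyloxy)-2-({2,4,5-tris(benzyloxy)-6-[(1R,2S)-1-(benzyloxy)-2-(triethylsilyloxy)propyl]-3-methoxybenzoyl}oxy)propyl]-3-methoxybenzoate | CC[Si](CC)(CC)O[C@@H](C)[C@H](OCc1ccccc1)c1c(OCc2ccccc2)c(OCc2ccccc2)c(OC)c(OCc2ccccc2)c1C(=O)O[C@@H](C)[C@H](OCc1ccccc1)c1cc(OCc2ccccc2)c(OC)c(OCc2ccccc2)c1C(=O)OCC=C
F9 | step 16 | 2,4-bis(benzyloxy)-6-[(1R,2S)-1-(benzyloxy)-2-({2,4,5-tris(benzyloxy)-6-[(1R,2S)-1-(benzyloxy)-2-(triethylsilyloxy)propyl]-3-methoxybenzoyl}oxy)propyl]-3-methoxybenzoic acid | CC[Si](CC)(CC)O[C@@H](C)[C@H](OCc1ccccc1)c1c(OCc2ccccc2)c(OCc2ccccc2)c(OC)c(OCc2ccccc2)c1C(=O)O[C@@H](C)[C@H](OCc1ccccc1)c1cc(OCc2ccccc2)c(OC)c(OCc2ccccc2)c1C(=O)O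
F10 | step 16 | 2,4-bis(benzyloxy)-6-[(1R,2S)-1-(benzyloxy)-2-({2,4,5-tris(benzyloxy)-6-[(1R,2S)-1-(benzyloxy)-2-hydroxypropyl]-3-methoxybenzoyl}oxy)propyl]-3-methoxybenzoic acid | O[C@@H](C)[C@H](OCc1ccccc1)c1c(OCc2ccccc2)c(OCc2ccccc2)c(OC)c(OCc2ccccc2)c1C(=O)O[C@@H](C)[C@H](OCc1ccccc1)c1cc(OCc2ccccc2)c(OC)c(OCc2ccccc2)c1C(=O)O
F0 | step 17 | none | none
A1 | alternative 1 | (2S)-1-oxopropan-2-yl 2,4,5-tris(benzyloxy)-6-[(1R,2R)-2-{[2,4-bis(benzyloxy)-6-iodo-3-methoxybenzoyl]oxy}-1-(tert-butyldimethylsilyloxy)propyl]-3-methoxybenzoate | O=C(O[C@H](C)[C@H](O[Si](C)(C)C(C)(C)C)c1c(OCc2ccccc2)c(OCc2ccccc2)c(OC)c(OCc2ccccc2)c1C(=O)O[C@@H](C)C=O)c1c(I)cc(OCc2ccccc2)c(OC)c1OCc1ccccc1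
A2 | alternative 1 | protected macrodiolide with free A-chain C1' hydroxyl (five phenols as benzyl ethers, B-chain C1' oxygen as tert-butyldimethylsilyl ether) | O=C1O[C@H](C)[C@H](O[Si](C)(C)C(C)(C)C)c2c(OCc3ccccc3)c(OCc3ccccc3)c(OC)c(OCc3ccccc3)c2C(=O)O[C@@H](C)[C@H](O)c2cc(OCc3ccccc3)c(OC)c(OCc3ccccc3)c21
A3 | alternative 2 | L-threonine | C[C@@H](O)[C@H](N)C(O)=O
A4 | alternative 2 | tert-butyl 3-[2-(benzyloxy)-1-hydroxy-3-methoxy-4-oxocyclobut-2-en-1-yl]-3-[(4R,5R)-2,2,5-trimethyl-1,3-dioxolan-4-yl]prop-2-enoate (carbinol centre and alkene geometry not fixed) | CC1(C)O[C@H](C)[C@H](O1)C(=CC(=O)OC(C)(C)C)C1(O)C(OCc2ccccc2)=C(OC)C1=O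
A5 | alternative 2 | tert-butyl 4-(benzyloxy)-2,5-dihydroxy-3-methoxy-6-[(4R,5R)-2,2,5-trimethyl-1,3-dioxolan-4-yl]benzoate | CC1(C)O[C@H](C)[C@H](O1)c1c(O)c(OCc2ccccc2)c(OC)c(O)c1C(=O)OC(C)(C)C
A6 | alternative 3 | allyl 2,4,5-tris(benzyloxy)-6-[(1R,2R)-1-(tert-butyldimethylsilyloxy)-2-{[(4R,5R)-4-(tert-butyldimethylsilyloxy)-5-(triethylsilyloxy)hex-2-ynoyl]oxy}propyl]-3-methoxybenzoate | CC[Si](CC)(CC)O[C@H](C)[C@H](O[Si](C)(C)C(C)(C)C)C#CC(=O)O[C@H](C)[C@H](O[Si](C)(C)C(C)(C)C)c1c(OCc2ccccc2)c(OCc2ccccc2)c(OC)c(OCc2ccccc2)c1C(=O)OCC=C
A7 | alternative 3 | 1,2-dimethoxy-1,3-bis(trimethylsilyloxy)buta-1,3-diene (geometry not fixed) | COC(O[Si](C)(C)C)=C(OC)C(=C)O[Si](C)(C)C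
A8 | alternative 3 | allyl 2,4,5-tris(benzyloxy)-6-[(1R,2R)-1-(tert-butyldimethylsilyloxy)-2-({6-[(1R,2R)-1-(tert-butyldimethylsilyloxy)-2-(triethylsilyloxy)propyl]-2,4-dihydroxy-3-methoxybenzoyl}oxy)propyl]-3-methoxybenzoate | CC[Si](CC)(CC)O[C@H](C)[C@H](O[Si](C)(C)C(C)(C)C)c1cc(O)c(OC)c(O)c1C(=O)O[C@H](C)[C@H](O[Si](C)(C)C(C)(C)C)c1c(OCc2ccccc2)c(OCc2ccccc2)c(OC)c(OCc2ccccc2)c1C(=O)OCC=C
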